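**Fading lead.** In Thursday's run the left-handed product led the right-handed product by less after 8.00 h (0.8 percentage points of the charge) than after 5.00 h (5.4 points), although product went on forming.

in all of them: left-handed substrate 0.050 M; right-handed substrate 0.050 M; free catalyst 10 mol%

| run | partner | protic impurity | remark | time |
|---|---|---|---|---|
| Thursday's | 1.1 equiv | 0.015 M | run made earlier |  |
| theta | 1.10 equiv | 0.0100 M |  | 3.0 d |
| gamma | 1.10 equiv | 0.0100 M |  | 1.5 d |

Thursday's run (percent of the left-handed substrate and right-handed substrate together charged)

| time / h | left-handed product / % | right-handed product / % |
|---|---|---|
| 0.667 | 3.2 | 1.2 |
| 2.00 | 5.7 | 2.8 |
| 3.00 | 6.8 | 3.1 |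
| 5.00 | 9.9 | 4.5 |
| 8.00 | 11.0 | 10.2 |

(each reading ± 1 percentage point)

- the flask that ends with the higher excess of left-handed product over right-handed product in the product, or "neither" when 2 percentage points or less lies between them (theta / gamma / neither)
- excess of left-handed product over right-handed product in the product at the end, theta
- excess of left-handed product over right-handed product in the product at the end, gamma

- free catalyst is single-handed; left-handed substrate and right-handed substrate are mirror images of each other, charged as a racemate, each of them at the stated concentration
- an excess is the difference of the two amounts in percent of their sum
- an excess is below zero if the other one leads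
- no earlier run changes the charge of protic impurity; that part of a forecast is a guess

**Memory time.** We call the time in which the lead falls to 36.8% of itself the memory time 1.57 h, a rough reading from these two points. It is far shorter than gamma's 1.5 d, so we take a late lead to be at most the product feed multiplied by the memory time.

**Bracket.** Mirror-image products have equal energy, so thermodynamic control puts the bound from below at zero. A crude bound from above is the 5.4 points lead over the product fraction 21.2% at 8.00 h, or 25.5%.

We tighten it by taking one partner per product, which gives a ceiling of 55.0% of the charge. We also take the feed to fall with time, so the end feed lies below the average since that last reading. The worst case ends at the ceiling, which gives estimated caps, no firmer than the memory time read, of 3.45% for gamma and 1.51% for theta. Gamma's cap stands above the margin of 2 points, so the bracket does not exclude gamma leading, and our choice of neither flask is a judgement beyond it.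

**Forecast.** The forecast gives 4% for theta and 9% for gamma, both above our caps , and it names gamma, because “the shorter run should keep slightly more excess”.

**Result.** The answer is neither: theta ends at 0.281% and gamma at 1.12%.

    partner + free catalyst + left-handed substrate → free catalyst + left-handed product (k = 5.60 M⁻² min⁻¹)
    partner + free catalyst + right-handed substrate → free catalyst + right-handed product (k = 0.0360 M⁻² min⁻¹)
    left-handed product ⇌ right-handed product (k = 0.00450 min⁻¹)
    partner + protic impurity → quenched reagent (k = 0.0470 M⁻¹ min⁻¹)
    free catalyst → spent catalyst (k = 2.10 × 10⁻⁴ min⁻¹)

**Longer wait.** Both results stand under their caps , and 0.84 points lies between them. The neighbouring flask is theta left until 12 d. The same memory time of 1.57 h, still the rough reading, with 280 h since Thursday's last reading, gives an estimated cap on its excess of 0.345%, lower than theta's estimated cap. That flask holds 20.6% left-handed product and 20.6% right-handed product, and its excess is 0.00692%.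

The runs were computed for an exercise; scatter was added.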